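**Assumption (stereochemistry):** The target SMILES has no stereodescriptors and the molecule has no stereocentre. The biaryl axis has only one ortho substituent on each ring, so I treat it as configurationally unspecified. No asymmetric step is needed and nothing can be scrambled.

**Ring labels:** A is the anisole ring, B the para-phenylene ring, C the catechol-derived ring and D the phenol ring of the biaryl.

## Retrosynthetic overview
1. Plagiochin D comes from its bis-benzyl ether C–D stilbene macrocycle by one hydrogenation, which saturates C=C and cleaves both OBn groups.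
2. The 16-membered macrocycle is the only ring formed, and it is closed at the C–D bridge by McMurry coupling of an open-chain dialdehyde.
3. The A–D biaryl bond comes from Suzuki coupling of an A-ring bromide with 4-benzyloxy-2-formylphenylboronic acid.
4. The saturated A–B bridge comes from 9-BBN hydroboration of 2-bromo-5-methoxystyrene, then B-alkyl Suzuki coupling of that borane with a B-ring iodide (Ar–I reacts before Ar–Br).
5. The B–O–C ether comes from Chan–Lam coupling. OMe and OH are differentiated from the start, since ring A is bought as the methyl ether and rings C and D as benzyl ethers.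

## Route

**Step 1**
Reactants: 1, 4-(benzyloxy)-3-hydroxybenzaldehyde; 2, 4-iodophenylboronic acid
Product: 3, 4-(benzyloxy)-3-(4-iodophenoxy)benzaldehyde
Conditions: 2 (2 equiv), Cu(OAc)2 (1 equiv), pyridine (5 equiv), 4 Å MS, CH2Cl2, air, rt, 24–48 h
Reagents that add atoms: 4-iodophenylboronic acid (2), OB(O)c1ccc(I)cc1
Why: Chan–Lam–Evans O-arylation forms the diaryl ether oxidatively at rt, where Ar–I, CHO and OBn are all inert.

**Step 2**
Reactants: 4, 2-bromo-5-methoxybenzaldehyde; 5, methyltriphenylphosphonium bromide
Product: 6, 1-bromo-4-methoxy-2-vinylbenzene (2-bromo-5-methoxystyrene)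
Conditions: 5 (1.3 equiv), KOt-Bu (1.25 equiv), THF, 0 °C → rt, 2 h; use the product promptly
Reagents that add atoms: methyltriphenylphosphonium bromide (5), C[P+](c1ccccc1)(c1ccccc1)c1ccccc1.[Br-] (supplies CH2)
Why: Wittig methylenation of a non-enolisable aryl aldehyde, with KOt-Bu rather than BuLi to avoid Br/Li exchange.

**Step 3**
Reactants: 6, 2-bromo-5-methoxystyrene; 7, 9-BBN
Product: 8, B-[2-(2-bromo-5-methoxyphenyl)ethyl]-9-borabicyclo[3.3.1]nonane, kept as a THF solution under Ar and carried forward without isolation
Conditions: 9-BBN (0.5 M in THF, 0.97 equiv relative to 6), 0 °C → rt, 4 h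
Reagents that add atoms: 9-BBN (7), [H]B1C2CCCC1CCC2 (adds H and the 9-borabicyclononyl unit)
Why: Anti-Markovnikov hydroboration of the styrene places boron on the terminal carbon with high regioselectivity, leaves Ar–Br untouched, and the slight excess of alkene leaves no B–H to reduce the aldehyde met in Step 4.

**Step 4**
Reactants: 8, the alkyl-9-BBN solution from Step 3; 3, the aryl iodide from Step 1
Product: 9, 4-(benzyloxy)-3-{4-[2-(2-bromo-5-methoxyphenyl)ethyl]phenoxy}benzaldehyde
Conditions:
- Stir 8 (1.3 equiv, THF solution) with 3 M aq Cs2CO3 (3 equiv) for 15 min.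
- Add 3 (1.0 equiv), PdCl2(dppf)·CH2Cl2 (5 mol %), AsPh3 (5 mol %) and DMF, then rt → 40 °C, 12 h.
- Use a non-oxidative aqueous work-up and chromatography, because H2O2 would cause Dakin oxidation of the aldehyde.

Reagents that add atoms: none beyond reactants 8 and 3 (the 9-BBN boron unit and iodide are both expelled)
Why: B-alkyl Suzuki–Miyaura coupling forms the saturated sp3–sp2 bridge directly, because oxidative addition at or near rt selects Ar–I over the hindered, electron-rich Ar–Br, and the hydroxyborate form of 8 does not reduce the aldehyde.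

**Step 5**
Reactants: 9, the aryl bromide from Step 4; 10, [4-(benzyloxy)-2-formylphenyl]boronic acid
Product: 11, 4-(benzyloxy)-2'-(2-{4-[2-(benzyloxy)-5-formylphenoxy]phenyl}ethyl)-4'-methoxy-[1,1'-biphenyl]-2-carbaldehyde
Conditions: 10 (1.5 equiv), Pd(OAc)2 (3 mol %), SPhos (6 mol %), K3PO4 (3 equiv), toluene/H2O 10:1, 90 °C, 8 h
Reagents that add atoms: [4-(benzyloxy)-2-formylphenyl]boronic acid (10), OB(O)c1ccc(OCc2ccccc2)cc1C=O
Why: Suzuki–Miyaura coupling with a biaryl phosphine engages the ortho-substituted, electron-rich bromide faster than the formylboronic acid protodeboronates, and both aldehydes and both benzyl ethers tolerate the conditions.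

**Step 6**
Reactants: 11, the dialdehyde from Step 5
Product: 12, O,O'-dibenzyl-dehydroplagiochin D, the 16-membered macrocycle with CH=CH between rings C and D (an E/Z mixture, which does not matter)
Conditions: TiCl4 (15 equiv), Zn (30 equiv), pyridine, THF, reflux 2 h; then 11 added by syringe pump over 12–16 h (final about 1–2 mM), reflux; aq K2CO3 quench
Reagents that add atoms: none
Why: Intramolecular McMurry coupling under pseudo-high dilution joins the only two carbonyls, helped by the flexible, already saturated A–B bridge, and the aryl ethers survive pre-reduced low-valent Ti.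

**Step 7**
Reactants: 12, the macrocyclic stilbene from Step 6
Product: 13, Plagiochin D
Conditions: H2 (1 atm), 10 % Pd/C, EtOAc/EtOH 1:1, rt, 12 h
Reagents that add atoms: none (H2 only)
Why: Catalytic hydrogenation saturates either alkene isomer and hydrogenolyses both aryl benzyl ethers in the same operation, while the aryl methyl ether and the diaryl ether are inert.

## Compound list
| No. | Name | SMILES | Role |
|---|---|---|---|
| 1 | 4-(benzyloxy)-3-hydroxybenzaldehyde | O=Cc1ccc(OCc2ccccc2)c(O)c1 | starting material |
| 2 | 4-iodophenylboronic acid | OB(O)c1ccc(I)cc1 | starting material |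
| 3 | 4-(benzyloxy)-3-(4-iodophenoxy)benzaldehyde | O=Cc1ccc(OCc2ccccc2)c(Oc2ccc(I)cc2)c1 | intermediate |
| 4 | 2-bromo-5-methoxybenzaldehyde | COc1ccc(Br)c(C=O)c1 | starting material |
| 5 | methyltriphenylphosphonium bromide | C[P+](c1ccccc1)(c1ccccc1)c1ccccc1.[Br-] | starting material |
| 6 | 1-bromo-4-methoxy-2-vinylbenzene | COc1ccc(Br)c(C=C)c1 | intermediate |
| 7 | 9-BBN (9-borabicyclo[3.3.1]nonane) | [H]B1C2CCCC1CCC2 | starting material |
| 8 | B-[2-(2-bromo-5-methoxyphenyl)ethyl]-9-BBN | COc1ccc(Br)c(CCB2C3CCCC2CCC3)c1 | intermediate (product of Step 3, used as a solution) |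
| 9 | 4-(benzyloxy)-3-{4-[2-(2-bromo-5-methoxyphenyl)ethyl]phenoxy}benzaldehyde | COc1ccc(Br)c(CCc2ccc(Oc3cc(C=O)ccc3OCc3ccccc3)cc2)c1 | intermediate |
| 10 | [4-(benzyloxy)-2-formylphenyl]boronic acid | OB(O)c1ccc(OCc2ccccc2)cc1C=O | starting material |
| 11 | open-chain A–D biaryl dialdehyde | COc1ccc(-c2ccc(OCc3ccccc3)cc2C=O)c(CCc2ccc(Oc3cc(C=O)ccc3OCc3ccccc3)cc2)c1 | intermediate |
| 12 | O,O'-dibenzyl-dehydroplagiochin D (E/Z) | COc1ccc2c(c1)CCc1ccc(cc1)Oc1cc(ccc1OCc1ccccc1)C=Cc1cc(OCc3ccccc3)ccc1-2 | intermediate |
| 13 | Plagiochin D (C29H26O4) | COc1ccc2c(c1)CCc1ccc(cc1)Oc1cc(ccc1O)CCc1cc(O)ccc1-2 | target |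

## Summary
**Total steps:** 7. Steps 3 and 4 are telescoped in one flask, so there are six isolations.
**Longest linear sequence:** 6 steps (Steps 2, 3, 4, 5, 6 and 7). The branch through Step 1 is 5 steps.

**Steps most likely to fail, each with a fallback**
1. **Step 6, McMurry macrocyclisation.** The risks are ring strain, oligomers and arrest at the pinacol. Fallback: close the biaryl bond last instead.
   - Carry out a Wittig reaction of 9 with [2-bromo-5-(benzyloxy)benzyl]triphenylphosphonium bromide.
   - Reduce the alkene with diimide.
   - Close the ring by intramolecular Pd(0)/(Me3Sn)2 Stille–Kelly coupling (or Ni(0) reductive coupling) of the open-chain dibromide, then debenzylate with H2, Pd/C.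
2. **Step 4, B-alkyl Suzuki coupling (with the Step 3 borane).** The risks are I/Br selectivity, self-coupling of 8 through its own Ar–Br, and the exposed aldehyde. Fallback: build the A–B bridge by olefination.
   - Protect 1 as its dioxolane.
   - Perform SNAr on 4-fluorobenzaldehyde (K2CO3, DMF).
   - Carry out a Wittig reaction with (2-bromo-5-methoxybenzyl)triphenylphosphonium bromide.
   - Reduce the stilbene with diimide and hydrolyse the acetal with acid to reach 9.
3. **Step 1, Chan–Lam coupling.** The phenol is ortho-substituted and electron-poor, and the boronic acid may be consumed by side reactions. Fallback: switch to a halide electrophile.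
   - Use an Ullmann–Ma etherification of 1 with excess 1,4-diiodobenzene (CuI, N,N-dimethylglycine, Cs2CO3, dioxane, 90 °C).
   - If that also fails, perform SNAr on 4-fluoronitrobenzene, reduce the nitro group and convert the amine to the iodide by Sandmeyer iodination to reach 3.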